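The carbocycle is numbered C1 (ketone), C2=C3, C4 (OAc), C5, spiro C6; the lactone is C7H2, C8(=O), O, C9H; the side chain is C10–C15. Everything rests on cutting C1–C6 and C4–C5: oxygen at C1 and C4 across C2=C3, next to quaternary C6, marks the cyclohexenone as an opened 7-oxanorbornene. One catalytic asymmetric [4+2] reaction of 2-methoxyfuran with an α-substituted acrolein that already carries C7–C8 as a methyl ester and C9 as the formyl group closes the carbocycle, sets C4 and C6, and unveils the 4-hydroxy-enone when the bridged ketal collapses. Acetylation and a Ni/Cr alkenylation with lactonisation complete the target.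

Key step: step 2

Remark: the target is taken as the (4S,6R,9R) isomer encoded by the SMILES (C4–OAc cis to C9 on the carbocycle); the (R)-catalyst of step 2 is assigned from the accepted pre-transition-state model for boron-bound 2-substituted acroleins, and its (S)-antipode would be used, with nothing else changed, if the sense of induction were the opposite.

Step 1
Reactants: 1 methyl 4-oxobutanoate
Product: 2 methyl 3-formylbut-3-enoate
Conditions: 37% aq. CH2O (1.0 equiv), pyrrolidine (10 mol%), propionic acid (10 mol%), i-PrOH, 45 °C; used without storage
Reagents that add atoms: formaldehyde, C=O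
Why: Amine-catalysed α-methylenation of an aldehyde (Mannich condensation followed by elimination of the amine): the enamine of 1 adds to the formaldehyde-derived iminium ion at the only enolisable aldehyde α-carbon and the secondary amine is expelled; a short reaction time and immediate use of 2 should limit migration of the alkene into conjugation with the ester and self-condensation.

Step 2
Reactants: 2 methyl 3-formylbut-3-enoate; 3 2-methoxyfuran
Product: 5 methyl 2-[(1R,5S)-1-formyl-5-hydroxy-2-oxocyclohex-3-en-1-yl]acetate, via bridged methoxy ketal 4 (not isolated)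
Conditions: (R)-3,3-diphenyl-1-(o-tolyl)tetrahydro-1H,3H-pyrrolo[1,2-c][1,3,2]oxazaborole (22 mol%), Tf2NH (20 mol%), CH2Cl2, −78 °C; then H2O–THF (pH 5 phosphate buffer), 0 °C
Reagents that add atoms: water, O
Why: The boron-bound aldehyde of 2 is attacked at its β-methylene by furan C5, the position activated by the methoxy donor, and the α-carbon bonds to the methoxy-bearing furan carbon in a concerted but asynchronous [4+2] cycloaddition (or through a short-lived zwitterion) to give bridged ketal 4; the strained bridging C1–O bond then ionises with help from the methoxy oxygen and water converts the oxocarbenium ion into the C1 ketone, leaving the former bridge oxygen as the C4 hydroxyl and C2=C3 in conjugation. The closest known reaction types are the chiral-Lewis-acid-catalysed, exo-selective Diels–Alder reactions of furans with 2-substituted acroleins and the opening of 2-alkoxyfuran cycloadducts to 4-hydroxycyclohex-2-enones. The six-membered carbocycle is closed by the cycloaddition itself, which forms C4–C5 and C1–C6 (in the stepwise limit a 6-(enolexo)-exo-trig attack of the boron enolate on the oxocarbenium carbon). C6 is controlled by the catalyst, whose formyl C–H···O contact holds the s-trans enal against one phenyl group so that the diene should reach the Re face of the α-carbon, and C4 is controlled relative to C6 by the exo position of the formyl group (syn to the oxygen bridge) that 2-substituted acroleins prefer, within the suprafacial geometry of the bicycle. The step needs regiocontrol, conjugate instead of carbonyl attack, and ring closure faster than proton loss from furan C5: the methoxy group polarises the diene, the unhindered β-methylene is the reactive site of the activated enal, low temperature and a non-basic medium disfavour re-aromatisation, and quaternary C6 rules out aromatisation of 5 to a phenol.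

Step 3
Reactants: 5 methyl 2-[(1R,5S)-1-formyl-5-hydroxy-2-oxocyclohex-3-en-1-yl]acetate
Product: 6 methyl 2-[(1R,5S)-5-acetoxy-1-formyl-2-oxocyclohex-3-en-1-yl]acetate
Conditions: Ac2O, pyridine, CH2Cl2, 0 °C
Reagents that add atoms: acetic anhydride, CC(=O)OC(C)=O
Why: O-Acylation of the secondary allylic alcohol with acetic anhydride and pyridine as a mild base, with retention at C4; no other hydroxyl is present, and leaving out stronger nucleophilic catalysts should spare the non-enolisable β-keto aldehyde from deformylation.

Step 4
Reactants: 7 pent-1-en-4-yne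
Product: 9 (1E)-1-iodo-2-methylpenta-1,4-diene, via alkenyl(dimethyl)alane 8 (not isolated)
Conditions: AlMe3 (2 equiv), Cp2ZrCl2 (20 mol%), CH2Cl2, 0 °C to rt; then I2, THF, −30 to 0 °C
Reagents that add atoms: trimethylaluminium, C[Al](C)C; iodine, [I][I]
Why: Negishi carboalumination: zirconocene-catalysed syn addition of a methyl–aluminium bond across the terminal alkyne places methyl on the internal carbon (the monosubstituted alkene does not react under these conditions), and iodinolysis of the alkenyl–aluminium bond with retention gives the (E)-iodide, which fixes the C10=C11 geometry.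

Step 5
Reactants: 9 (1E)-1-iodo-2-methylpenta-1,4-diene; 10 2-methylbut-3-en-2-ol
Product: 11 (3E,6E)-7-iodo-2,6-dimethylhepta-3,6-dien-2-ol
Conditions: second-generation Hoveyda–Grubbs catalyst (5 mol%), 10 (5 equiv), 1,4-benzoquinone (10 mol%), CH2Cl2, 40 °C
Reagents that add atoms: none
Why: Olefin cross-metathesis between the unhindered terminal alkene of 9 and the tertiary allylic alcohol 10, which homodimerises slowly and is used in excess; the bulky carbinol end should enforce the (E)-geometry at C13=C14, the trisubstituted iodoalkene is too hindered to engage the ruthenium carbene, and benzoquinone suppresses migration of the skipped diene.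

Step 6
Reactants: 6 methyl 2-[(1R,5S)-5-acetoxy-1-formyl-2-oxocyclohex-3-en-1-yl]acetate; 11 (3E,6E)-7-iodo-2,6-dimethylhepta-3,6-dien-2-ol
Product: 14 [(1R,5R,9S)-1-[(1E,4E)-6-hydroxy-2,6-dimethylhepta-1,4-dien-1-yl]-3,6-dioxo-2-oxaspiro[4.5]dec-7-en-9-yl] acetate (the target), via alkenylchromium dichloride 12 (not isolated), via hydroxy ester 13 (not isolated)
Conditions: CrCl2 (4 equiv), NiCl2 (2 mol%), DMSO, rt; then PPTS (cat.), CH2Cl2, rt if ring closure is incomplete
Reagents that add atoms: none
Why: Nozaki–Hiyama–Kishi reaction followed by lactonisation: nickel-catalysed activation of the C–I bond and transmetalation to trivalent chromium give 12 with retention of the (E)-geometry, and 12 adds to the aldehyde only, leaving the enone, acetate, ester and free tertiary alcohol untouched; C9 should be set by a chelate of trivalent chromium between the C9 aldehyde oxygen and the C1 ketone oxygen (Cram chelate control), in which the alkenyl group arrives on the face turned away from the CH2CO2Me arm (the C5 side) and gives the (9R)-carbinol 13; its C9 oxygen then closes onto the methyl ester in a 5-exo-trig acyl substitution helped by quaternary C6 (Thorpe–Ingold effect), releasing methanol.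

Compound list
1 | methyl 4-oxobutanoate | COC(=O)CCC=O | starting material
2 | methyl 3-formylbut-3-enoate | COC(=O)CC(=C)C=O | intermediate
3 | 2-methoxyfuran | COc1ccco1 | starting material
4 | methyl 2-[(1S,2R,4S)-2-formyl-1-methoxy-7-oxabicyclo[2.2.1]hept-5-en-2-yl]acetate (formyl exo, syn to the oxygen bridge) | CO[C@]12C=C[C@H](C[C@]1(C=O)CC(=O)OC)O2 | intermediate
5 | methyl 2-[(1R,5S)-1-formyl-5-hydroxy-2-oxocyclohex-3-en-1-yl]acetate | O[C@@H]1C=CC(=O)[C@@](C=O)(CC(=O)OC)C1 | intermediate
6 | methyl 2-[(1R,5S)-5-acetoxy-1-formyl-2-oxocyclohex-3-en-1-yl]acetate | CC(=O)O[C@@H]1C=CC(=O)[C@@](C=O)(CC(=O)OC)C1 | intermediate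
7 | pent-1-en-4-yne | C=CCC#C | starting material
8 | dimethyl[(1E)-2-methylpenta-1,4-dien-1-yl]alane | C[Al](C)/C=C(\C)CC=C | intermediate
9 | (1E)-1-iodo-2-methylpenta-1,4-diene | I/C=C(\C)CC=C | intermediate
10 | 2-methylbut-3-en-2-ol | CC(C)(O)C=C | starting material
11 | (3E,6E)-7-iodo-2,6-dimethylhepta-3,6-dien-2-ol | I/C=C(\C)C/C=C/C(C)(C)O | intermediate
12 | [(1E,4E)-6-hydroxy-2,6-dimethylhepta-1,4-dien-1-yl]chromium dichloride | Cl[Cr](Cl)/C=C(\C)C/C=C/C(C)(C)O | intermediate
13 | methyl 2-[(1R,5S)-5-acetoxy-1-[(1R,2E,5E)-1,7-dihydroxy-3,7-dimethylocta-2,5-dien-1-yl]-2-oxocyclohex-3-en-1-yl]acetate | CC(=O)O[C@@H]1C=CC(=O)[C@@]([C@H](O)/C=C(\C)C/C=C/C(C)(C)O)(CC(=O)OC)C1 | intermediate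
14 | [(1R,5R,9S)-1-[(1E,4E)-6-hydroxy-2,6-dimethylhepta-1,4-dien-1-yl]-3,6-dioxo-2-oxaspiro[4.5]dec-7-en-9-yl] acetate | CC(=O)O[C@@H]1C=CC(=O)[C@@]2(CC(=O)O[C@@H]2/C=C(\C)C/C=C/C(C)(C)O)C1 | target

Total step count: 6. Longest linear sequence: 4 steps (steps 1, 2, 3 and 6, from 1). The side chain takes 2 steps (4 and 5) before the convergent step 6.

Steps most likely to fail

Step 2. Ring closure of the catalyst-bound zwitterion may be slow, so that the absolute face is decided by a background or stepwise pathway (low enantiomeric purity), or the intermediate re-aromatises by proton loss from furan C5. The fallback separates ring construction from absolute control. Setting out from 2 and 3, the cycloaddition is run without chiral information (ZnCl2 in CH2Cl2 at −40 °C, or no catalyst under high pressure, where the concerted path avoids the ionic intermediate) and worked up as in step 2. It passes through the racemic ketal, that is 4 together with its mirror image methyl 2-[(1R,2S,4R)-2-formyl-1-methoxy-7-oxabicyclo[2.2.1]hept-5-en-2-yl]acetate F1. It gives the racemic hydroxy aldehyde, that is 5 together with methyl 2-[(1S,5R)-1-formyl-5-hydroxy-2-oxocyclohex-3-en-1-yl]acetate F2. Lipase-catalysed transesterification (Burkholderia cepacia lipase, vinyl acetate, t-BuOMe, rt, stopped near half conversion) is then expected, by the empirical rule for secondary alcohols with the larger substituent on the C5–C6 side, to acetylate 5 and leave F2, so that the route is rejoined at 6. If the enzyme preferred the other antipode, the acetate formed would be methyl 2-[(1S,5R)-5-acetoxy-1-formyl-2-oxocyclohex-3-en-1-yl]acetate F3 and the recovered alcohol 5 would re-enter at step 3.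

Step 6. The alkenylchromium may add through an open instead of a chelated transition state and so attack the wrong face of the C9 aldehyde, giving the C9-epimeric lactone; retro-aldol loss of the new β-hydroxy ketone before lactonisation is a second leak. The fallback moves stereocontrol from the substrate to the reagent. Setting out from 6 and 11, a catalytic asymmetric Ni/Cr coupling is used: CrCl2 (10 mol%) bound to a chiral oxazoline–sulfonamide ligand, NiCl2(2,9-dimethyl-1,10-phenanthroline) (2 mol%), Mn powder, Cp2ZrCl2, LiCl, MeCN, rt. The ligand antipode is chosen for the (R)-carbinol. The same hydroxy ester 13 forms and lactonises, and the route is rejoined at 14; no new compound is made.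

Step 3. The C4 hydroxyl may add to the cis C9 formyl group (bridged lactol) and be acylated there, or the non-enolisable β-keto aldehyde may lose its formyl group under nucleophilic conditions (retro-Claisen cleavage). The fallback changes the order of events so that no acylation is done while the aldehyde is present. Setting out from 5 and 11, the Ni/Cr coupling of step 6 is run with one more equivalent of CrCl2 for the free hydroxyl; lactol and hydroxy aldehyde interconvert and are drained through the aldehyde. Via 12 and the triol ester methyl 2-[(1R,5S)-1-[(1R,2E,5E)-1,7-dihydroxy-3,7-dimethylocta-2,5-dien-1-yl]-5-hydroxy-2-oxocyclohex-3-en-1-yl]acetate F4 this gives the hydroxy lactone (1R,5R,9S)-9-hydroxy-1-[(1E,4E)-6-hydroxy-2,6-dimethylhepta-1,4-dien-1-yl]-2-oxaspiro[4.5]dec-7-ene-3,6-dione F5. Ac2O, pyridine, CH2Cl2, 0 °C then acetylates the secondary C4 hydroxyl in preference to the tertiary C15 hydroxyl, and the route ends at 14.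

Further compounds
F1 | step 2 | methyl 2-[(1R,2S,4R)-2-formyl-1-methoxy-7-oxabicyclo[2.2.1]hept-5-en-2-yl]acetate | CO[C@@]12C=C[C@@H](C[C@@]1(C=O)CC(=O)OC)O2
F2 | step 2 | methyl 2-[(1S,5R)-1-formyl-5-hydroxy-2-oxocyclohex-3-en-1-yl]acetate | O[C@H]1C=CC(=O)[C@](C=O)(CC(=O)OC)C1
F3 | step 2 | methyl 2-[(1S,5R)-5-acetoxy-1-formyl-2-oxocyclohex-3-en-1-yl]acetate | CC(=O)O[C@H]1C=CC(=O)[C@](C=O)(CC(=O)OC)C1
F0 | step 6 | none | none
F4 | step 3 | methyl 2-[(1R,5S)-1-[(1R,2E,5E)-1,7-dihydroxy-3,7-dimethylocta-2,5-dien-1-yl]-5-hydroxy-2-oxocyclohex-3-en-1-yl]acetate | O[C@@H]1C=CC(=O)[C@@]([C@H](O)/C=C(\C)C/C=C/C(C)(C)O)(CC(=O)OC)C1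
F5 | step 3 | (1R,5R,9S)-9-hydroxy-1-[(1E,4E)-6-hydroxy-2,6-dimethylhepta-1,4-dien-1-yl]-2-oxaspiro[4.5]dec-7-ene-3,6-dione | O[C@@H]1C=CC(=O)[C@@]2(CC(=O)O[C@@H]2/C=C(\C)C/C=C/C(C)(C)O)C1
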